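I began from the leftover X: the catalyst in this flask has to meet it, and X meanwhile pairs off with itself without any catalyst.

J 0.40 M; X 1.00 M; Q 8.0 mM

    J + Q → J.Q (k1 = 27.6 M⁻¹ s⁻¹)
    X + J.Q → X.J.Q (k2 = 1.95 M⁻¹ s⁻¹)
    X.J.Q → Z (k3 = 10.0 s⁻¹)
    Z ⇌ Q + E (K4 = 0.66 M, k4 = 13.8 s⁻¹)
    2 X → X2 (k5 = 0.209 M⁻¹ s⁻¹)

- a doubled species enters its step squared and goes two at a time
- charge of J (flask): 0.40 M

- the form that holds most of the catalyst when 5.0% of the J are converted (Q / Z / J.Q / X.J.Q)
- its share of the catalyst then
- apparent order in Q when 5.0% of the J are converted (percent change of the rate of making E for one percent more Q charged)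

I reckoned one turn of a catalyst unit as a round of waits, each being one over the rate per unit. Capture of J took 0.0906 s, the change of X.J.Q 0.100 s and the release from Z 0.0725 s, together 0.263 s. I dropped the return of E onto Q, which ran slower per Q than capture of J.

The wait of J.Q for X was 0.513 s at the charge, longer than those together, so the crossing of control lay before the start: J.Q was the resting state, and its meeting with X the rate-limiting step.

The round began at 0.776 s, so in my reckoning the whole charge of catalyst, once circling with X at its charge, stood for a slope of E of 10.3 mM s⁻¹. Pairing took X at 0.418 M s⁻¹ at the charge, far faster than the catalyst then turned, so I reckoned X from pairing. One over X then climbs straight with time, and so does the round. Its slope is the creep, the seconds added to the round per second of run, which is the doubled pairing constant over the constant of X meeting J.Q: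

creep = 0.214

With no sharp knee, the curve of E bent steadily, and the round grew exponentially with E made. The mark meant 20.0 mM of J gone; I counted the catalyst charge as holding J, which left 12.0 mM as E:

round at the mark = 1.07 s, reached after 1.37 s, with E rising at 7.48 mM s⁻¹

The longest wait then gave J.Q, with a share of 75.4%. More charge also reaches the mark on a shorter round, so the order came out as one plus the creep times J converted per catalyst:

order = 1.54

The forecast named J.Q at 74%, below my share, with order 1.5, saying “the rate rises faster than the catalyst charge”.

This flask gave J.Q at 76.2% and an order of 1.5. It reached the mark at 1.72 s, later than my 1.37 s. Carried on to 12.0 s, the creep gave a reckoned round of 3.35 s, of which the wait for X made 92.1%, and J.Q in this flask then stood at 92.1% of the catalyst.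

The numbers of this flask are those of an exercise.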